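**Remarks on the chemistry**

- C2 of the target is (S) (O1 > C1' > C3 > H) and the side-chain alkene is Z. The lactone 8 and its ring-opened product 11 map atom for atom onto ring B (lactone O1–C8a = O–C4', C4a = the chain-bearing carbon, C3=C4 = the Z-alkene, C2 = the carbinol carbon, C6 = C1', C8 = the prenylated carbon), so no structure needs correcting.
- Step 4 consumes two equivalents of 9 for each molecule of 8, one for each new C–CH3 bond. The further excess only keeps the hard nucleophile in surplus.
- The boron partner is made as the free boronic acid, because the cationic palladium–pyridine-oxazoline system is established for boronic acids and a pinacol ester may transmetalate too slowly.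
- The (R)-ligand is specified on the assumption that the facial sense by which the (S)-ligand turns cyclic enones into (R) β-aryl ketones also holds for chromones. This would be confirmed on 19 with a simple arylboronic acid before 15 is committed, and the ligand antipode used if the sense is reversed.
- Ring A is protected as triisopropylsilyl (TIPS) ethers, put on at the acetophenone stage, so that the chelated 5-hydroxyl of a chromone never has to be silylated.

## Structural features

The target 21 is a (2S)-flavanone: a 5,7-dihydroxychroman-4-one (rings A and C) that carries at C2 a 1,3,4,5-tetrasubstituted benzene ring B. Ring B has a methoxy group at C4', a prenyl group on one neighbouring carbon and a (Z)-3-hydroxy-3-methylbut-1-enyl chain on the other, so that the C4' oxygen is flanked on both sides. C2 is the only stereocentre and has no stereogenic neighbour, but it is benzylic, bound to O1 and β to the C4 ketone, and is therefore lost through retro-oxa-Michael opening to the 2'-hydroxychalcone as soon as base meets the ring A phenols. The fragile groups are the cis tertiary allylic alcohol conjugated with an electron-rich arene (ionisation, Z to E isomerisation and ring closure onto the C4' oxygen in acid), the two side-chain alkenes (no hydrogenation, no strong electrophiles) and the phenols of ring A. The real difficulty is therefore not ring C but the Z-configured styrenyl carbinol ortho to an oxygen, together with the need to set C2 late and to unmask ring A without acid, base or hydrogen. The key step uses the fact that the C4' oxygen, C4', the adjacent ring carbon, the two alkene carbons and the carbinol carbon are the atoms O1, C8a, C4a, C4, C3 and C2 of a coumarin: the endocyclic cis C3=C4 bond of the lactone is the Z-alkene, and the lactone carbonyl carbon becomes the carbinol carbon once it has taken up two methyl groups.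

## Logic of the disconnections

**21 to 20.** The two phenolic O–H bonds of ring A are traded for O–Si bonds. Fluoride buffered with acetic acid is the one unmasking that touches neither C2, nor the allylic carbinol, nor the alkenes. Nothing is gained in skeleton, but the phenols stay silent through the C–C bond-forming step. The forward step must keep the medium below the basicity at which ring C opens.

**20 to 15 and 19.** The C2–C1' bond is cut. It is the only bond at the stereocentre that lies outside a ring, it divides the molecule into two halves of similar size, and forming it by catalytic conjugate arylation sets C2 in the same operation. Ring C is then present beforehand as a flat, achiral heterocycle. The forward step must transfer the aryl group from boron to C2 of an electron-rich enone with face control, without base and in the presence of the free tertiary alcohol.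

**19 to 17 to 16.** O1–C2 and C2–C3 are cut, so that C2 becomes a one-carbon unit at the formate oxidation level condensed onto the acetyl methyl group (through 18). The two O–Si bonds are then cut back to 16. Silylation is placed at the stage of 16 because one ortho hydroxyl is still free of chelation there. The forward steps must silylate two of three hydroxyls and close the pyranone without shedding silicon.

**15 to 12.** The C1'–B bond is replaced by C1'–Br. Bromine is the one handle that is inert in every step back to 1 (it also blocks the para position of the phenol) and can still be exchanged for lithium at −78 °C. The exchange must outrun any reaction of the alkyllithium with the styrenyl double bond, and the boronic acid must be freed without strong acid.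

**12 to 11.** The O–CH3 bond is cut. The phenol of 11 is the nucleophile that would close onto the allylic carbinol, and the methyl ether that 21 needs anyway serves as the lock. The forward step must methylate a doubly flanked phenol and leave the tertiary alcohol alone.

**11 to 8 and two equivalents of 9.** Both C–CH3 bonds at the carbinol carbon are cut and the phenol oxygen is reconnected to that carbon as a lactone. A Z-alkene that would otherwise need a selective olefination or semi-reduction becomes the endocyclic double bond of a six-membered ring, where no other geometry exists. Two C–C bonds and the alkene geometry then come from one operation on a flat bicycle. The forward step must deliver both methyl groups to the carbonyl carbon and none to C4, leave C–Br and the prenyl group untouched, and be worked up without acid.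

**8 to 5 and 6.** The C3=C4 bond and the lactone O1–C2 bond are cut. An ortho-hydroxy aldehyde and a two-carbon ester ylide are simpler and fix the position of the lactone. The forward step must isomerise the first-formed trans ester so that the phenol can reach the ester, hence the high temperature.

**5 to 3.** The aryl–CHO bond is cut. Only one position ortho to the hydroxyl is free, so a phenoxide-directed formylation has no regiochemical choice. The method must not be electrophilic enough to attack the prenyl alkene.

**3 to 1 and 2.** The aryl–CH2 bond of the prenyl group is cut. Both partners are commercial, and bromine blocks the para position. The forward step must favour C- over O-alkylation and attack the primary terminus of 2.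

## Other disconnections considered

Alternative 1: The cut is through O1–C8a and C4–C4a, so that ring C is built on an aryne. In the forward key step CsF releases the aryne from the silyl triflate A1, the pre-formed alkoxide of the hydroxy ester A2 adds to the aryne carbon remote from the neighbouring allyloxy group, and the aryl anion, now placed between two oxygens, acylates itself on the ester to give the flavanone A3. In its favour: both bonds to ring A form in one step, the regiochemistry follows from the polarisation of a 3-alkoxyaryne, and C2 is carried in from a β-hydroxy ester, a class for which asymmetric reduction of the keto ester is dependable. The allyl ethers would later fall to Pd(PPh3)4 (zerovalent palladium) and a soft nucleophile. Against it here: the aryl anion has the acidic α-CH2 of the ester within reach, so proton transfer competes with acylation. The β-alkoxide can fragment by retro-aldol, and fluoride and alkoxide in the flask can open A3 by E1cB elimination and erode C2. A1 needs its own multi-step synthesis. The iodide of A3 still has to become the side chain by Sonogashira coupling with the alkynol A4 and semi-hydrogenation over Pd/CaCO3 poisoned with Pb(OAc)2, in the presence of one prenyl and two allyl double bonds. On structure the alternative is the better plan for the source of chirality, which is a reduction and not a catalytic addition to a hindered chromone, and the equal of the chosen plan in the mildness of the final deprotection. On mechanism the chosen plan is better founded, because its Z geometry follows from ring size and not from catalyst selectivity, and each of its steps has close analogy. On step economy the alternative is longer, by an estimated four to six operations against the 10 steps chosen.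

Alternative 2: The cut is the C3–C4 bond. In the forward key step a thiazolium-derived carbene and a mild base convert the aldehyde of A5 into a Breslow intermediate, whose nucleophilic carbon displaces the primary tosylate intramolecularly (6-exo-tet) to give the bis(allyl) ether A6; deallylation would complete the synthesis. In its favour: the ring closure is metal-free and nearly neutral. C2 is a spectator in the key step, so its integrity depends only on earlier steps. The complete ring B, Z-carbinol included, can be present, and it would still be made by the same lactone opening, so on that point the two plans are equal. The alternative is better in one respect: it avoids conjugate addition to an electron-rich chromone. Against it here: the O1–C2 bond must be made beforehand as a configurationally defined secondary benzylic aryl ether, (R) in A5 because the priorities change. Etherification of a doubly ortho-substituted, ortho-formyl phenol with a benzylic alcohol of an electron-rich arene invites ionisation and loss of configuration. The diol that supplies the tosylate needs an asymmetric dihydroxylation that discriminates between three alkenes. In the key step, base-induced elimination of the tosylate and intermolecular benzoin condensation compete. On mechanism the chosen plan sets C2 in one catalytic step, where the alternative needs three or four stoichiometric ones. On step economy the alternative is longer by an estimated five steps.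

Alternative 3: The cut is the C2–C3 bond. In the forward key step Rh2(PTTL)4 (whichever enantiomer gives 2S), a divalent rhodium dimer, decomposes the diazoketone A7, and the carbenoid carbon inserts into a benzylic C–H bond of the ArCH2–O group, closing ring C and creating C2 of the flavanone A8. In its favour: the precursor comes from simple etherification and acylation chemistry. The C–H bond is doubly activated (benzylic and α to oxygen), and ring and stereocentre arise together from an achiral ether, which is the more direct construction of ring C. The TIPS groups are those of the chosen plan, so the final deprotection is equal. Against it here: the ether oxygen sits 1,5 to the carbenoid, so oxonium ylide formation followed by a [1,2]-shift to a five-membered ring is a serious competitor of the six-membered insertion. Face control with acceptor-only carbenoids is usually moderate. The prenyl alkene is a cyclopropanation site. The diazoketone requires diazomethane or a diazo-transfer sequence. As with A3, the iodide of A8 still needs A4 and a semi-hydrogenation. On mechanism the chosen plan is expected to give the higher and more predictable enantioselectivity and a geometrically unambiguous alkene. On step economy the alternative is estimated to be three or four steps longer.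

Key step: step 4

## Route

Step 1
Reactants: 1 4-bromophenol; 2 1-bromo-3-methylbut-2-ene (prenyl bromide)
Product: 3 4-bromo-2-(3-methylbut-2-enyl)phenol
Conditions: NaH (1.0 equiv), PhMe, 0 °C; then 2 (0.9 equiv), rt
Reagents that add atoms: none
Why: Ortho-C-alkylation of a sodium phenoxide in a non-polar solvent: the aggregated ion pair shields oxygen and passes the allylic bromide to the ortho carbon by SN2 attack at its primary terminus, the para position being blocked by bromine; the dienone tautomerises to 3, and the O-prenyl ether and 2,6-diprenyl by-products should be separable by chromatography.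

Step 2
Reactants: 3 4-bromo-2-(3-methylbut-2-enyl)phenol
Product: 5 5-bromo-2-hydroxy-3-(3-methylbut-2-enyl)benzaldehyde, via hydroxymethylphenol magnesium salt 4 (not isolated)
Conditions: MgCl2, Et3N, (CH2O)n, MeCN, reflux; cold 1 M HCl work-up
Reagents that add atoms: formaldehyde (as paraformaldehyde), C=O
Why: Casnati–Skattebøl ortho-formylation: the magnesium phenoxide delivers formaldehyde to the only free ortho position to give 4, which is oxidised in the flask by a second formaldehyde through an Oppenauer-type hydride transfer; nothing electrophilic enough to attack the prenyl alkene is present.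

Step 3
Reactants: 5 5-bromo-2-hydroxy-3-(3-methylbut-2-enyl)benzaldehyde; 6 ethyl (triphenylphosphoranylidene)acetate
Product: 8 6-bromo-8-(3-methylbut-2-enyl)-2H-chromen-2-one, via ethyl (E)-hydroxycinnamate 7 (not isolated)
Conditions: 6 (1.2 equiv), PhNEt2, reflux (ca. 215 °C), N2
Reagents that add atoms: none
Why: Wittig olefination with a stabilised ylide gives mainly the E-ester 7; at the reflux temperature of the amine the double bond equilibrates and the Z-form is drained off irreversibly by lactonisation with loss of ethanol, the standard one-flask coumarin synthesis from salicylaldehydes, which is commonly applied to prenylated substrates.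

Step 4
Reactants: 8 6-bromo-8-(3-methylbut-2-enyl)-2H-chromen-2-one; 9 methylmagnesium bromide
Product: 11 4-bromo-2-[(Z)-3-hydroxy-3-methylbut-1-enyl]-6-(3-methylbut-2-enyl)phenol, via Z-enone magnesium phenoxide 10 (not isolated)
Conditions: 8 added to MeMgBr (4 equiv), THF, 0 °C to rt; pH 7 phosphate buffer, 0 °C; crude 11 used at once
Reagents that add atoms: methylmagnesium bromide (second equivalent), C[Mg]Br
Why: Two equivalents of 9 are consumed: the first methyl group adds to the lactone carbonyl, the tetrahedral alkoxide collapses by expelling the aryloxide, and the resulting Z-enone, held as the magnesium phenoxide 10, takes up the second methyl group at its carbonyl carbon; buffered hydrolysis of the dialkoxide should give 11. The closest known reaction type is the addition of excess methyl Grignard reagent or methyllithium to coumarins, the first half of the classical route to 2,2-dimethyl-2H-chromenes. No ring is closed (the pyranone ring is opened) and no stereocentre is created. The Z geometry is not selected but inherited: C3=C4 of 8 is cis by ring constraint, and neither addition breaks that double bond or adds across it. The selectivity that matters is carbonyl (1,2) over conjugate (1,4) addition in both events; a hard, copper-free methyl nucleophile in THF and inverse addition into excess reagent should secure it, with CeCl3 or methyllithium held in reserve. The aryl bromide does not exchange with a methyl Grignard reagent at this temperature and the prenyl alkene is inert. Because acid would cyclodehydrate 11, the work-up is neutral and cold and the phenol is methylated straight away.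

Step 5
Reactants: 11 4-bromo-2-[(Z)-3-hydroxy-3-methylbut-1-enyl]-6-(3-methylbut-2-enyl)phenol
Product: 12 (Z)-4-[5-bromo-2-methoxy-3-(3-methylbut-2-enyl)phenyl]-2-methylbut-3-en-2-ol
Conditions: MeI (1.5 equiv), K2CO3 (2 equiv), DMF, rt
Reagents that add atoms: iodomethane, CI
Why: Williamson etherification: carbonate deprotonates only the phenol, whose oxygen, although flanked on both sides, is reached by the small electrophile while the tertiary alcohol stays free; with the phenol capped, acid-triggered closure to a chromene is no longer possible and 12 should survive chromatography on base-washed silica.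

Step 6
Reactants: 12 (Z)-4-[5-bromo-2-methoxy-3-(3-methylbut-2-enyl)phenyl]-2-methylbut-3-en-2-ol
Product: 15 [3-[(Z)-3-hydroxy-3-methylbut-1-enyl]-4-methoxy-5-(3-methylbut-2-enyl)phenyl]boronic acid, via dilithiated aryllithium 13 (not isolated), via lithium triisopropoxyborate 14 (not isolated)
Conditions: n-BuLi (2.2 equiv), THF, −78 °C; B(OiPr)3 (3 equiv), −78 °C to rt; sat. aq. NH4Cl
Reagents that add atoms: triisopropyl borate, CC(C)OB(OC(C)C)OC(C)C; water, O
Why: Bromine–lithium exchange followed by borate trapping: the first equivalent of butyllithium removes the hydroxyl proton, the second exchanges the unhindered aryl bromide within minutes at −78 °C, faster than any addition to the styrenyl double bond, and the ate complex 14 is hydrolysed by the ammonium buffer without exposure to strong acid.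

Step 7
Reactants: 16 2',4',6'-trihydroxyacetophenone
Product: 17 1-[2-hydroxy-4,6-bis(triisopropylsilyloxy)phenyl]ethanone
Conditions: TIPSCl (2.2 equiv), imidazole (4.5 equiv), DMF, 0 °C to rt
Reagents that add atoms: chlorotriisopropylsilane, CC(C)[Si](Cl)(C(C)C)C(C)C
Why: Selective silylation: the para hydroxyl and one ortho hydroxyl react, while the second ortho hydroxyl is held in a hydrogen bond to the acetyl oxygen and stays free for the later ring closure; bulky aryl TIPS ethers tolerate the mildly acidic steps that follow and still fall to fluoride.

Step 8
Reactants: 17 1-[2-hydroxy-4,6-bis(triisopropylsilyloxy)phenyl]ethanone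
Product: 19 5,7-bis(triisopropylsilyloxy)-4H-chromen-4-one, via dimethylaminoenone 18 (not isolated)
Conditions: Me2NCH(OMe)2 (2 equiv), PhMe, 90 °C; then AcOH, 60 °C
Reagents that add atoms: N,N-dimethylformamide dimethyl acetal, COC(OC)N(C)C
Why: Enaminone route to chromones: condensation at the acetyl methyl group gives 18, and in acetic acid the free ortho hydroxyl adds to the protonated enaminone (6-endo addition) with loss of dimethylamine; silylating first keeps the aminal from methylating free phenols.

Step 9
Reactants: 15 [3-[(Z)-3-hydroxy-3-methylbut-1-enyl]-4-methoxy-5-(3-methylbut-2-enyl)phenyl]boronic acid; 19 5,7-bis(triisopropylsilyloxy)-4H-chromen-4-one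
Product: 20 (2S)-2-[3-[(Z)-3-hydroxy-3-methylbut-1-enyl]-4-methoxy-5-(3-methylbut-2-enyl)phenyl]-5,7-bis(triisopropylsilyloxy)chroman-4-one
Conditions: Pd(OCOCF3)2 (10 mol%), (R)-4-tert-butyl-2-(pyridin-2-yl)-4,5-dihydrooxazole [(R)-t-BuPyOX] (12 mol%), NH4PF6 (30 mol%), H2O (5 equiv), ClCH2CH2Cl, 60 °C; 19 (1.5 equiv)
Reagents that add atoms: none
Why: Enantioselective conjugate addition of an arylboronic acid to a chromone under cationic divalent palladium–pyridine-oxazoline catalysis: transmetalation gives an aryl–palladium species that inserts C2=C3, and the palladium enolate is protonated by water, so no base is present and ring C cannot open. C2 is set in the insertion step by the tert-butyl group of the ligand, which shields one face of the bound enone; the (R)-ligand is expected to direct the aryl group to the face that gives (2S).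

Step 10
Reactants: 20 (2S)-2-[3-[(Z)-3-hydroxy-3-methylbut-1-enyl]-4-methoxy-5-(3-methylbut-2-enyl)phenyl]-5,7-bis(triisopropylsilyloxy)chroman-4-one
Product: 21 (2S)-5,7-dihydroxy-2-[3-[(Z)-3-hydroxy-3-methylbut-1-enyl]-4-methoxy-5-(3-methylbut-2-enyl)phenyl]-2,3-dihydro-4H-chromen-4-one
Conditions: TBAF (2.5 equiv), AcOH (3 equiv), THF, 0 °C
Reagents that add atoms: none
Why: Fluoride-induced cleavage of aryl silyl ethers, buffered with acetic acid so that the liberated phenoxides are protonated at once and the retro-oxa-Michael opening that would racemise C2 cannot start; the medium is too weakly acidic to ionise the tertiary allylic alcohol.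

## Compound list

1 | 4-bromophenol | Oc1ccc(Br)cc1 | starting material
2 | 1-bromo-3-methylbut-2-ene (prenyl bromide) | CC(C)=CCBr | starting material
3 | 4-bromo-2-(3-methylbut-2-enyl)phenol | CC(C)=CCc1cc(Br)ccc1O | intermediate
4 | 4-bromo-2-(hydroxymethyl)-6-(3-methylbut-2-enyl)phenol (magnesium salt in the flask) | OCc1cc(Br)cc(CC=C(C)C)c1O | intermediate (not isolated)
5 | 5-bromo-2-hydroxy-3-(3-methylbut-2-enyl)benzaldehyde | O=Cc1cc(Br)cc(CC=C(C)C)c1O | intermediate
6 | ethyl (triphenylphosphoranylidene)acetate | CCOC(=O)C=P(c1ccccc1)(c1ccccc1)c1ccccc1 | starting material
7 | ethyl (E)-3-[5-bromo-2-hydroxy-3-(3-methylbut-2-enyl)phenyl]prop-2-enoate | CCOC(=O)/C=C/c1cc(Br)cc(CC=C(C)C)c1O | intermediate (not isolated)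
8 | 6-bromo-8-(3-methylbut-2-enyl)-2H-chromen-2-one | O=c1ccc2cc(Br)cc(CC=C(C)C)c2o1 | intermediate
9 | methylmagnesium bromide | C[Mg]Br | starting material
10 | (Z)-4-[5-bromo-2-hydroxy-3-(3-methylbut-2-enyl)phenyl]but-3-en-2-one (bromomagnesium phenoxide in the flask) | CC(=O)/C=C\c1cc(Br)cc(CC=C(C)C)c1O | intermediate (not isolated)
11 | 4-bromo-2-[(Z)-3-hydroxy-3-methylbut-1-enyl]-6-(3-methylbut-2-enyl)phenol | Oc1c(/C=C\C(C)(C)O)cc(Br)cc1CC=C(C)C | intermediate
12 | (Z)-4-[5-bromo-2-methoxy-3-(3-methylbut-2-enyl)phenyl]-2-methylbut-3-en-2-ol | COc1c(/C=C\C(C)(C)O)cc(Br)cc1CC=C(C)C | intermediate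
13 | lithium (Z)-4-[5-lithio-2-methoxy-3-(3-methylbut-2-enyl)phenyl]-2-methylbut-3-en-2-olate | [Li]c1cc(/C=C\C(C)(C)O[Li])c(OC)c(CC=C(C)C)c1 | intermediate (not isolated)
14 | dilithium salt of the aryl(triisopropoxy)borate of the same alkoxide | [Li+].[Li+].COc1c(/C=C\C(C)(C)[O-])cc([B-](OC(C)C)(OC(C)C)OC(C)C)cc1CC=C(C)C | intermediate (not isolated)
15 | [3-[(Z)-3-hydroxy-3-methylbut-1-enyl]-4-methoxy-5-(3-methylbut-2-enyl)phenyl]boronic acid | COc1c(/C=C\C(C)(C)O)cc(B(O)O)cc1CC=C(C)C | intermediate
16 | 2',4',6'-trihydroxyacetophenone | CC(=O)c1c(O)cc(O)cc1O | starting material
17 | 1-[2-hydroxy-4,6-bis(triisopropylsilyloxy)phenyl]ethanone | CC(=O)c1c(O)cc(O[Si](C(C)C)(C(C)C)C(C)C)cc1O[Si](C(C)C)(C(C)C)C(C)C | intermediate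
18 | (E)-3-(dimethylamino)-1-[2-hydroxy-4,6-bis(triisopropylsilyloxy)phenyl]prop-2-en-1-one | CN(C)/C=C/C(=O)c1c(O)cc(O[Si](C(C)C)(C(C)C)C(C)C)cc1O[Si](C(C)C)(C(C)C)C(C)C | intermediate (not isolated)
19 | 5,7-bis(triisopropylsilyloxy)-4H-chromen-4-one | O=c1ccoc2cc(O[Si](C(C)C)(C(C)C)C(C)C)cc(O[Si](C(C)C)(C(C)C)C(C)C)c12 | intermediate
20 | (2S)-2-[3-[(Z)-3-hydroxy-3-methylbut-1-enyl]-4-methoxy-5-(3-methylbut-2-enyl)phenyl]-5,7-bis(triisopropylsilyloxy)chroman-4-one | COc1c(/C=C\C(C)(C)O)cc([C@@H]2CC(=O)c3c(O[Si](C(C)C)(C(C)C)C(C)C)cc(O[Si](C(C)C)(C(C)C)C(C)C)cc3O2)cc1CC=C(C)C | intermediate
21 | (2S)-5,7-dihydroxy-2-[3-[(Z)-3-hydroxy-3-methylbut-1-enyl]-4-methoxy-5-(3-methylbut-2-enyl)phenyl]-2,3-dihydro-4H-chromen-4-one | COc1c(/C=C\C(C)(C)O)cc([C@@H]2CC(=O)c3c(O)cc(O)cc3O2)cc1CC=C(C)C | target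

## Step count and least certain steps

Total step count: 10. Longest linear sequence: 8 steps (steps 1 to 6, 9 and 10); the chromone 19 comes from a 2-step branch (steps 7 and 8).

**Step 4 (key step).** Partial conjugate addition of the methyl nucleophile at C4 of the lactone or of the intermediate enone may occur, because the template is a Michael acceptor. Cyclodehydration during isolation is the second risk, because the cis arrangement that is wanted also places the phenol within reach of the carbinol carbon. The fallback makes the Z-alkene in another way and sets out from 5. Methylation (MeI, K2CO3, DMF) would give 5-bromo-2-methoxy-3-(3-methylbut-2-enyl)benzaldehyde F1. A Z-selective Ando olefination with ethyl (diphenoxyphosphoryl)acetate and NaH in THF at −78 °C would give ethyl (Z)-3-[5-bromo-2-methoxy-3-(3-methylbut-2-enyl)phenyl]prop-2-enoate F2. Excess MeMgBr with CeCl3 would then turn the ester into the tertiary alcohol, coming back to the route at 12.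

**Step 9.** Insertion into the electron-rich, peri-substituted chromone may be so slow that protodeboronation of the boronic acid wins. The Lewis-acidic cationic palladium and the ammonium salt may ionise the tertiary allylic alcohol or isomerise the Z-alkene. Facial discrimination may be insufficient. The fallback changes both the protecting-group plan and the metal and sets out from 12. Silylation with TESOTf and 2,6-lutidine would give triethyl{[(Z)-4-[5-bromo-2-methoxy-3-(3-methylbut-2-enyl)phenyl]-2-methylbut-3-en-2-yl]oxy}silane F3. Lithiation and borylation as in step 6 would give [4-methoxy-3-(3-methylbut-2-enyl)-5-[(Z)-3-methyl-3-(triethylsilyloxy)but-1-enyl]phenyl]boronic acid F4. A Hayashi–Miyaura addition to 19 with a neutral monovalent rhodium catalyst ([Rh(OH)(cod)]2 with a chiral diene or an electron-poor biaryl bisphosphine, aqueous toluene, no added base) would give (2S)-2-[4-methoxy-3-(3-methylbut-2-enyl)-5-[(Z)-3-methyl-3-(triethylsilyloxy)but-1-enyl]phenyl]-5,7-bis(triisopropylsilyloxy)chroman-4-one F5. The conditions of step 10 with one more equivalent of fluoride, warmed to room temperature if the tertiary silyl ether lags, would remove all three silyl groups, coming back to the route at 21.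

**Step 6.** The exchange may be incomplete, or butyllithium may add to the styrenyl double bond under the direction of the neighbouring lithium alkoxide. Boron may be lost, or the carbinol ionised, during hydrolysis and isolation of the polar boronic acid. The fallback replaces the organolithium by a palladium-catalysed borylation and sets out from 12. Miyaura borylation with B2pin2, PdCl2(dppf) and KOAc in dioxane at 85 °C would give (Z)-4-[2-methoxy-3-(3-methylbut-2-enyl)-5-(4,4,5,5-tetramethyl-1,3,2-dioxaborolan-2-yl)phenyl]-2-methylbut-3-en-2-ol F6, which can be chromatographed. Oxidative cleavage of the pinacol ester with NaIO4 and NH4OAc in aqueous acetone would come back to the route at 15.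

**Step 1.** O-alkylation and double ortho-alkylation may compete with the single ortho-C-prenylation, because the phenoxide is ambident and the product is as nucleophilic as the starting phenol. The fallback sets out from 1. O-allylation (allyl bromide, K2CO3, acetone) would give 1-(allyloxy)-4-bromobenzene F7. Aromatic Claisen rearrangement at about 200 °C would give 2-allyl-4-bromophenol F8. Cross-metathesis with excess 2-methylbut-2-ene and the second-generation Grubbs catalyst RuCl2(=CHPh)(H2IMes)(PCy3) would turn allyl into prenyl, coming back to the route at 3.

**Step 3.** E to Z isomerisation of the cinnamate may be incomplete, or the ortho-prenylphenol may cyclise thermally onto its own double bond at 215 °C. The fallback sets out from 5. A Z-selective Ando olefination (ethyl (diphenoxyphosphoryl)acetate, 2.2 equiv NaH, THF, −78 °C to rt) would give ethyl (Z)-3-[5-bromo-2-hydroxy-3-(3-methylbut-2-enyl)phenyl]prop-2-enoate F9. Its phenoxide should lactonise on warming to room temperature, coming back to the route at 8 without any strong heating.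

## Further compounds

F1 | step 4 | 5-bromo-2-methoxy-3-(3-methylbut-2-enyl)benzaldehyde | COc1c(C=O)cc(Br)cc1CC=C(C)C
F2 | step 4 | ethyl (Z)-3-[5-bromo-2-methoxy-3-(3-methylbut-2-enyl)phenyl]prop-2-enoate | CCOC(=O)/C=C\c1cc(Br)cc(CC=C(C)C)c1OC
F3 | step 9 | triethyl{[(Z)-4-[5-bromo-2-methoxy-3-(3-methylbut-2-enyl)phenyl]-2-methylbut-3-en-2-yl]oxy}silane | COc1c(/C=C\C(C)(C)O[Si](CC)(CC)CC)cc(Br)cc1CC=C(C)C
F4 | step 9 | [4-methoxy-3-(3-methylbut-2-enyl)-5-[(Z)-3-methyl-3-(triethylsilyloxy)but-1-enyl]phenyl]boronic acid | COc1c(/C=C\C(C)(C)O[Si](CC)(CC)CC)cc(B(O)O)cc1CC=C(C)C
F5 | step 9 | (2S)-2-[4-methoxy-3-(3-methylbut-2-enyl)-5-[(Z)-3-methyl-3-(triethylsilyloxy)but-1-enyl]phenyl]-5,7-bis(triisopropylsilyloxy)chroman-4-one | COc1c(/C=C\C(C)(C)O[Si](CC)(CC)CC)cc([C@@H]2CC(=O)c3c(O[Si](C(C)C)(C(C)C)C(C)C)cc(O[Si](C(C)C)(C(C)C)C(C)C)cc3O2)cc1CC=C(C)C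
F6 | step 6 | (Z)-4-[2-methoxy-3-(3-methylbut-2-enyl)-5-(4,4,5,5-tetramethyl-1,3,2-dioxaborolan-2-yl)phenyl]-2-methylbut-3-en-2-ol | COc1c(/C=C\C(C)(C)O)cc(B2OC(C)(C)C(C)(C)O2)cc1CC=C(C)C
F7 | step 1 | 1-(allyloxy)-4-bromobenzene | C=CCOc1ccc(Br)cc1
F8 | step 1 | 2-allyl-4-bromophenol | C=CCc1cc(Br)ccc1O
F9 | step 3 | ethyl (Z)-3-[5-bromo-2-hydroxy-3-(3-methylbut-2-enyl)phenyl]prop-2-enoate | CCOC(=O)/C=C\c1cc(Br)cc(CC=C(C)C)c1O
A1 | alternative 1 | 3,5-bis(allyloxy)-2-(trimethylsilyl)phenyl trifluoromethanesulfonate | C=CCOc1cc(OCC=C)c([Si](C)(C)C)c(OS(=O)(=O)C(F)(F)F)c1
A2 | alternative 1 | ethyl (S)-3-hydroxy-3-[3-iodo-4-methoxy-5-(3-methylbut-2-enyl)phenyl]propanoate | CCOC(=O)C[C@H](O)c1cc(I)c(OC)c(CC=C(C)C)c1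
A3 | alternative 1 | (S)-5,7-bis(allyloxy)-2-[3-iodo-4-methoxy-5-(3-methylbut-2-enyl)phenyl]chroman-4-one | COc1c(I)cc([C@@H]2CC(=O)c3c(OCC=C)cc(OCC=C)cc3O2)cc1CC=C(C)C
A4 | alternative 1 | 2-methylbut-3-yn-2-ol | CC(C)(O)C#C
A5 | alternative 2 | 2,4-bis(allyloxy)-6-[(1R)-1-[3-[(Z)-3-hydroxy-3-methylbut-1-enyl]-4-methoxy-5-(3-methylbut-2-enyl)phenyl]-2-(tosyloxy)ethoxy]benzaldehyde | COc1c(/C=C\C(C)(C)O)cc([C@H](COS(=O)(=O)c2ccc(C)cc2)Oc2cc(OCC=C)cc(OCC=C)c2C=O)cc1CC=C(C)C
A6 | alternative 2 | (S)-5,7-bis(allyloxy)-2-[3-[(Z)-3-hydroxy-3-methylbut-1-enyl]-4-methoxy-5-(3-methylbut-2-enyl)phenyl]chroman-4-one | COc1c(/C=C\C(C)(C)O)cc([C@@H]2CC(=O)c3c(OCC=C)cc(OCC=C)cc3O2)cc1CC=C(C)C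
A7 | alternative 3 | 2-diazo-1-[2-[[3-iodo-4-methoxy-5-(3-methylbut-2-enyl)phenyl]methoxy]-4,6-bis(triisopropylsilyloxy)phenyl]ethan-1-one | COc1c(I)cc(COc2cc(O[Si](C(C)C)(C(C)C)C(C)C)cc(O[Si](C(C)C)(C(C)C)C(C)C)c2C(=O)C=[N+]=[N-])cc1CC=C(C)C
A8 | alternative 3 | (S)-2-[3-iodo-4-methoxy-5-(3-methylbut-2-enyl)phenyl]-5,7-bis(triisopropylsilyloxy)chroman-4-one | COc1c(I)cc([C@@H]2CC(=O)c3c(O[Si](C(C)C)(C(C)C)C(C)C)cc(O[Si](C(C)C)(C(C)C)C(C)C)cc3O2)cc1CC=C(C)C
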